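Ring A of unit 1 (the 4-methoxyphenyl flavone) is opened at C7–C8 and C4a–C5. This removes the C5–C6–C7 malonyl unit and leaves a 4-pyranone that is already ring C. The feature exploited is that the pyranone's benzylic carbon (future C8, already bonded to C6'' of unit 2) and its C3 (future C4a) are the two nucleophilic carbons of one dienolate. A malonyl bis-electrophile bridges them in one operation, so the hindered C8–C6'' bond, present from the start as a benzylic bond, becomes the biaryl axis by aromatisation instead of cross-coupling. The precursor is tribenzylated apigenin bearing a [6-(4-methoxyphenyl)-4-oxopyran-2-yl]methyl group at C6''.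

Key step: step 8

Remark: the target SMILES fixes no configuration at the C8–C6'' axis and the molecule has no stereocentre, so the racemic biaryl is taken as the target. In steps 1–7 unprimed locants refer to the flavone being elaborated; its C6 is C6'' of the target.

Step 1
Reactants: 1 apigenin (5,7-dihydroxy-2-(4-hydroxyphenyl)chromen-4-one)
Product: 2 7-(benzyloxy)-2-[4-(benzyloxy)phenyl]-5-hydroxychromen-4-one
Conditions: BnBr (2.2 equiv), K2CO3, DMF, 20 °C
Reagents that add atoms: benzyl bromide, BrCc1ccccc1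
Why: Williamson etherification; the 7- and 4'-hydroxyls are the acidic, unchelated phenols, whereas the 5-hydroxyl is hydrogen-bonded to the C4 carbonyl and should stay free under these mild conditions.

Step 2
Reactants: 2 7-(benzyloxy)-2-[4-(benzyloxy)phenyl]-5-hydroxychromen-4-one
Product: 3 7-(benzyloxy)-2-[4-(benzyloxy)phenyl]-5-(prop-2-enyloxy)chromen-4-one
Conditions: allyl bromide (3 equiv), K2CO3, DMF, 70 °C
Reagents that add atoms: allyl bromide, C=CCBr
Why: Williamson etherification under forcing conditions alkylates the only remaining, chelated 5-hydroxyl and so places the allyl group on the oxygen next to C6.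

Step 3
Reactants: 3 7-(benzyloxy)-2-[4-(benzyloxy)phenyl]-5-(prop-2-enyloxy)chromen-4-one
Product: 4 7-(benzyloxy)-2-[4-(benzyloxy)phenyl]-5-hydroxy-6-(prop-2-enyl)chromen-4-one
Conditions: PhNEt2, 200 °C
Reagents that add atoms: none
Why: Aromatic Claisen rearrangement; of the two positions ortho to O5 only C6 carries hydrogen (the other is C4a), so the [3,3] shift should deliver the allyl group to C6 and enolisation restores the chelated phenol.

Step 4
Reactants: 4 7-(benzyloxy)-2-[4-(benzyloxy)phenyl]-5-hydroxy-6-(prop-2-enyl)chromen-4-one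
Product: 5 5,7-bis(benzyloxy)-2-[4-(benzyloxy)phenyl]-6-(prop-2-enyl)chromen-4-one
Conditions: BnBr (1.5 equiv), Cs2CO3, nBu4NI (cat.), DMF, 60 °C
Reagents that add atoms: benzyl bromide, BrCc1ccccc1
Why: Williamson etherification of the hindered 5-phenol through its caesium salt; capping it prevents hemiacetal or benzofuran formation with the side-chain carbonyl made next and removes an acidic proton before the enolate steps.

Step 5
Reactants: 5 5,7-bis(benzyloxy)-2-[4-(benzyloxy)phenyl]-6-(prop-2-enyl)chromen-4-one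
Product: 6 2-{5,7-bis(benzyloxy)-2-[4-(benzyloxy)phenyl]-4-oxochromen-6-yl}acetaldehyde
Conditions: OsO4 (2 mol%), NaIO4 (4 equiv), 2,6-lutidine, dioxane/H2O, 20 °C
Reagents that add atoms: osmium tetroxide, O=[Os](=O)(=O)=O; sodium periodate, [Na+].[O-]I(=O)(=O)=O
Why: Lemieux–Johnson oxidation (catalytic dihydroxylation with in situ periodate glycol cleavage); the terminal alkene should react far faster than the conjugated, electron-poor chromone C2–C3 bond, and 2,6-lutidine suppresses over-oxidation.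

Step 6
Reactants: 6 2-{5,7-bis(benzyloxy)-2-[4-(benzyloxy)phenyl]-4-oxochromen-6-yl}acetaldehyde; 7 1-(4-methoxyphenyl)butane-1,3-dione
Product: 9 6-{5,7-bis(benzyloxy)-2-[4-(benzyloxy)phenyl]-4-oxochromen-6-yl}-5-hydroxy-1-(4-methoxyphenyl)hexane-1,3-dione (racemic), via dilithium dianion 8 (not isolated)
Conditions: 7 (1.6 equiv), LiN(iPr)2 (3.3 equiv), THF, −78 → 0 °C; then 6, −78 °C; aq. NH4Cl
Reagents that add atoms: none
Why: Aldol addition of a β-diketone dianion; the second deprotonation occurs at the terminal methyl, and this more basic carbon should add to the aldehyde at −78 °C faster than it enolises it, giving a racemic carbinol centre that step 7 removes.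

Step 7
Reactants: 9 6-{5,7-bis(benzyloxy)-2-[4-(benzyloxy)phenyl]-4-oxochromen-6-yl}-5-hydroxy-1-(4-methoxyphenyl)hexane-1,3-dione
Product: 11 2-({5,7-bis(benzyloxy)-2-[4-(benzyloxy)phenyl]-4-oxochromen-6-yl}methyl)-6-(4-methoxyphenyl)pyran-4-one, via triketone 10 (not isolated)
Conditions: Dess–Martin periodinane (1.2 equiv), CH2Cl2, 0 → 20 °C, aqueous work-up; then TsOH·H2O (0.2 equiv), toluene, 60 °C
Reagents that add atoms: none
Why: Dess–Martin oxidation of the secondary alcohol gives the 1,3,5-triketone, whose enol should cyclodehydrate under acid catalysis (one outer carbonyl oxygen adds to the other outer carbonyl, then water is lost) to the 2,6-disubstituted 4-pyranone, the standard triketone-to-γ-pyrone closure.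

Step 8
Reactants: 11 2-({5,7-bis(benzyloxy)-2-[4-(benzyloxy)phenyl]-4-oxochromen-6-yl}methyl)-6-(4-methoxyphenyl)pyran-4-one; 12 bis(2,4,6-trichlorophenyl) malonate
Product: 16 8-{5,7-bis(benzyloxy)-2-[4-(benzyloxy)phenyl]-4-oxochromen-6-yl}-5,7-dihydroxy-2-(4-methoxyphenyl)chromen-4-one, via lithium dienolate 13 (not isolated), via keto ester 14 (not isolated), via acylketene 15 (not isolated)
Conditions: LiN(SiMe3)2 (2.2 equiv), THF, −78 °C; then 12 (1.1 equiv), −78 → 20 °C, then 60 °C; 1 M HCl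
Reagents that add atoms: none
Why: Proposed new method: LiN(SiMe3)2 removes the doubly activated benzylic proton of 11 to give dienolate 13 (charge shared by C8, pyranone C3 and O4), while the second equivalent deprotonates the C–H acidic malonate 12, whose enolate ejects trichlorophenoxide to give a slim (aryloxycarbonyl)ketene; C8 of 13 adds to the ketene carbon (C7–C8), keto ester 14 loses the second trichlorophenoxide by the same E1cB path to give acylketene 15, and the C8-enolate of 15, a dienylketene spanning C4a=C8a–C8=C7–C6=C5, closes and tautomerises to the 5,7-diol. The closest known reactions are the condensations of bis(2,4,6-trichlorophenyl) malonates with 1,3-dinucleophiles through ketene intermediates, the side-chain acylation of lithiated 2-alkyl-4-pyranones, the Claisen-type C-acylation of lithium enolates by ketenes that aryl ester enolates release, and the six-electron electrocyclisation of dienylketenes in benzannulations. Ring A closes by thermal disrotatory 6π electrocyclisation (equivalently a six-membered C-acylation of pyranone C3 by the ketene carbon), which forms C4a–C5. No stereocentre results, because the sp3 C8 of 14 and 15 becomes aromatic and the C8–C6'' axis forms as a racemate. The selectivity needed is carbon over oxygen acylation of 13 followed by carbon closure: the lithium counter-ion in THF favours carbon, an O4-acyl enol ester is itself an active ester that the liberated trichlorophenoxide returns to the pool whereas C-acylation drains irreversibly into the aromatic ring, and once C8 is acylated the ketene can reach no acylatable oxygen through a six-membered ring (O1 is a ring ether and the flanking phenols are benzylated).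

Step 9
Reactants: 16 8-{5,7-bis(benzyloxy)-2-[4-(benzyloxy)phenyl]-4-oxochromen-6-yl}-5,7-dihydroxy-2-(4-methoxyphenyl)chromen-4-one
Product: 17 8-[5,7-dihydroxy-2-(4-hydroxyphenyl)-4-oxochromen-6-yl]-5,7-dihydroxy-2-(4-methoxyphenyl)chromen-4-one (target, CNP0310322.0)
Conditions: H2 (1 atm), 10% Pd/C, THF/MeOH, 20 °C
Reagents that add atoms: none
Why: Catalytic hydrogenolysis of the three aryl benzyl ethers; the aryl methyl ether is inert and the chromone C2–C3 bonds should not be reduced at 1 atm and room temperature.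

Compound list
1 | apigenin | O=c1cc(-c2ccc(O)cc2)oc2cc(O)cc(O)c12 | starting material
2 | 7-(benzyloxy)-2-[4-(benzyloxy)phenyl]-5-hydroxychromen-4-one | O=c1cc(-c2ccc(OCc3ccccc3)cc2)oc2cc(OCc3ccccc3)cc(O)c12 | intermediate
3 | 7-(benzyloxy)-2-[4-(benzyloxy)phenyl]-5-(prop-2-enyloxy)chromen-4-one | C=CCOc1cc(OCc2ccccc2)cc2oc(-c3ccc(OCc4ccccc4)cc3)cc(=O)c12 | intermediate
4 | 7-(benzyloxy)-2-[4-(benzyloxy)phenyl]-5-hydroxy-6-(prop-2-enyl)chromen-4-one | C=CCc1c(OCc2ccccc2)cc2oc(-c3ccc(OCc4ccccc4)cc3)cc(=O)c2c1O | intermediate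
5 | 5,7-bis(benzyloxy)-2-[4-(benzyloxy)phenyl]-6-(prop-2-enyl)chromen-4-one | C=CCc1c(OCc2ccccc2)cc2oc(-c3ccc(OCc4ccccc4)cc3)cc(=O)c2c1OCc1ccccc1 | intermediate
6 | 2-{5,7-bis(benzyloxy)-2-[4-(benzyloxy)phenyl]-4-oxochromen-6-yl}acetaldehyde | O=CCc1c(OCc2ccccc2)cc2oc(-c3ccc(OCc4ccccc4)cc3)cc(=O)c2c1OCc1ccccc1 | intermediate
7 | 1-(4-methoxyphenyl)butane-1,3-dione | COc1ccc(C(=O)CC(C)=O)cc1 | starting material
8 | dilithium 1-(4-methoxyphenyl)buta-1,3-diene-1,3-diolate (dianion of 7) | [Li+].[Li+].COc1ccc(cc1)C([O-])=CC([O-])=C | intermediate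
9 | 6-{5,7-bis(benzyloxy)-2-[4-(benzyloxy)phenyl]-4-oxochromen-6-yl}-5-hydroxy-1-(4-methoxyphenyl)hexane-1,3-dione (racemic at C5) | COc1ccc(C(=O)CC(=O)CC(O)Cc2c(OCc3ccccc3)cc3oc(-c4ccc(OCc5ccccc5)cc4)cc(=O)c3c2OCc2ccccc2)cc1 | intermediate
10 | 6-{5,7-bis(benzyloxy)-2-[4-(benzyloxy)phenyl]-4-oxochromen-6-yl}-1-(4-methoxyphenyl)hexane-1,3,5-trione | COc1ccc(C(=O)CC(=O)CC(=O)Cc2c(OCc3ccccc3)cc3oc(-c4ccc(OCc5ccccc5)cc4)cc(=O)c3c2OCc2ccccc2)cc1 | intermediate
11 | 2-({5,7-bis(benzyloxy)-2-[4-(benzyloxy)phenyl]-4-oxochromen-6-yl}methyl)-6-(4-methoxyphenyl)pyran-4-one | COc1ccc(-c2cc(=O)cc(Cc3c(OCc4ccccc4)cc4oc(-c5ccc(OCc6ccccc6)cc5)cc(=O)c4c3OCc3ccccc3)o2)cc1 | intermediate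
12 | bis(2,4,6-trichlorophenyl) malonate | O=C(CC(=O)Oc1c(Cl)cc(Cl)cc1Cl)Oc1c(Cl)cc(Cl)cc1Cl | starting material
13 | lithium 2-({5,7-bis(benzyloxy)-2-[4-(benzyloxy)phenyl]-4-oxochromen-6-yl}methylidene)-6-(4-methoxyphenyl)-2H-pyran-4-olate (exocyclic alkene geometry not defined) | [Li+].COc1ccc(cc1)C1=CC([O-])=CC(=Cc2c(OCc3ccccc3)cc3oc(-c4ccc(OCc5ccccc5)cc4)cc(=O)c3c2OCc2ccccc2)O1 | intermediate
14 | 2,4,6-trichlorophenyl 4-{5,7-bis(benzyloxy)-2-[4-(benzyloxy)phenyl]-4-oxochromen-6-yl}-4-[6-(4-methoxyphenyl)-4-oxopyran-2-yl]-3-oxobutanoate (racemic at C4, formed as its lithium enolate) | COc1ccc(-c2cc(=O)cc(C(C(=O)CC(=O)Oc3c(Cl)cc(Cl)cc3Cl)c3c(OCc4ccccc4)cc4oc(-c5ccc(OCc6ccccc6)cc5)cc(=O)c4c3OCc3ccccc3)o2)cc1 | intermediate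
15 | 4-{5,7-bis(benzyloxy)-2-[4-(benzyloxy)phenyl]-4-oxochromen-6-yl}-4-[6-(4-methoxyphenyl)-4-oxopyran-2-yl]but-1-ene-1,3-dione (racemic at C4) | COc1ccc(-c2cc(=O)cc(C(C(=O)C=C=O)c3c(OCc4ccccc4)cc4oc(-c5ccc(OCc6ccccc6)cc5)cc(=O)c4c3OCc3ccccc3)o2)cc1 | intermediate
16 | 8-{5,7-bis(benzyloxy)-2-[4-(benzyloxy)phenyl]-4-oxochromen-6-yl}-5,7-dihydroxy-2-(4-methoxyphenyl)chromen-4-one | COc1ccc(-c2cc(=O)c3c(O)cc(O)c(-c4c(OCc5ccccc5)cc5oc(-c6ccc(OCc7ccccc7)cc6)cc(=O)c5c4OCc4ccccc4)c3o2)cc1 | intermediate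
17 | 8-[5,7-dihydroxy-2-(4-hydroxyphenyl)-4-oxochromen-6-yl]-5,7-dihydroxy-2-(4-methoxyphenyl)chromen-4-one | COc1ccc(-c2cc(=O)c3c(O)cc(O)c(-c4c(O)cc5oc(-c6ccc(O)cc6)cc(=O)c5c4O)c3o2)cc1 | target

Total step count: 9. Longest linear sequence: 9 steps (1 to 17); 7 and 12 are bought.

Steps most likely to fail

Step 8. Proton transfer from the acidic malonate may consume the dienolate faster than carbon–carbon bond formation. The dienolate may also be acylated at O4, or at pyranone C3 first, after which the acylketene can lactonise onto O4 to a fused 2-pyranone. The ketene may oligomerise. The fallback uses known chemistry and makes the biaryl bond by Suzuki–Miyaura coupling; it sets out from 2 and returns to the route at 17. Iodination of 2 ortho to the free 5-hydroxyl (BnNMe3 ICl2, CaCO3, CH2Cl2/MeOH) should give 7-(benzyloxy)-2-[4-(benzyloxy)phenyl]-5-hydroxy-6-iodochromen-4-one F1. Benzylation (BnBr, Cs2CO3, DMF) then gives 5,7-bis(benzyloxy)-2-[4-(benzyloxy)phenyl]-6-iodochromen-4-one F2. In parallel, commercial acacetin F3 is dibenzylated (BnBr, K2CO3, DMF, 80 °C) to 5,7-bis(benzyloxy)-2-(4-methoxyphenyl)chromen-4-one F4. Iodination at C8, the position expected for a fully alkylated 5,7-dioxygenated ring (I2, CF3CO2Ag, CH2Cl2), gives 5,7-bis(benzyloxy)-8-iodo-2-(4-methoxyphenyl)chromen-4-one F5. Miyaura borylation (B2pin2, PdCl2(dppf), KOAc, dioxane, 90 °C) gives 5,7-bis(benzyloxy)-2-(4-methoxyphenyl)-8-(4,4,5,5-tetramethyl-1,3,2-dioxaborolan-2-yl)chromen-4-one F6. Coupling of F2 with F6 (Pd(OAc)2, SPhos, K3PO4, toluene/H2O, 100 °C) should give 5,7-bis(benzyloxy)-8-{5,7-bis(benzyloxy)-2-[4-(benzyloxy)phenyl]-4-oxochromen-6-yl}-2-(4-methoxyphenyl)chromen-4-one F7. Hydrogenolysis of F7 (H2, 10% Pd/C, THF/MeOH) delivers 17.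

Step 6. The strongly basic dianion may enolise the arylacetaldehyde instead of adding to it, so that the aldehyde is recovered or condenses with itself. The fallback is a Lewis-acid-mediated vinylogous Mukaiyama aldol without strong base; it sets out from 6 and 7 and returns at 9. Diketone 7 is bis-silylated in one pot (Me3SiOTf, 2.2 equiv, Et3N, Et2O, 0 °C) to 1-(4-methoxyphenyl)-1,3-bis(trimethylsilyloxy)buta-1,3-diene F8. Its terminal carbon should add to 6 under BF3·OEt2 in CH2Cl2 at −78 °C, and aqueous work-up gives 9.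

Step 7. Oxidation may spill over to the doubly activated methylene groups of the enolised diketone, the aldol may revert, or the acid may strip the peri 5-benzyl ether during ring closure. The fallback reaches the triketone at the carboxylic acid level, so no alcohol oxidation is needed; it sets out from 6 and returns at 10. Pinnick oxidation of 6 (NaClO2, NaH2PO4, 2-methyl-2-butene, tBuOH/H2O) gives 2-{5,7-bis(benzyloxy)-2-[4-(benzyloxy)phenyl]-4-oxochromen-6-yl}acetic acid F9. Amide coupling (MeNHOMe·HCl, EDC·HCl, iPr2NEt, CH2Cl2) gives 2-{5,7-bis(benzyloxy)-2-[4-(benzyloxy)phenyl]-4-oxochromen-6-yl}-N-methoxy-N-methylacetamide F10. Acylation of dianion 8 (3 equiv, THF, −78 → 0 °C) with F10 gives 10, which is closed with TsOH as in step 7.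

Further compounds
F1 | step 8 | 7-(benzyloxy)-2-[4-(benzyloxy)phenyl]-5-hydroxy-6-iodochromen-4-one | O=c1cc(-c2ccc(OCc3ccccc3)cc2)oc2cc(OCc3ccccc3)c(I)c(O)c12
F2 | step 8 | 5,7-bis(benzyloxy)-2-[4-(benzyloxy)phenyl]-6-iodochromen-4-one | O=c1cc(-c2ccc(OCc3ccccc3)cc2)oc2cc(OCc3ccccc3)c(I)c(OCc3ccccc3)c12
F3 | step 8 | acacetin (5,7-dihydroxy-2-(4-methoxyphenyl)chromen-4-one) | COc1ccc(-c2cc(=O)c3c(O)cc(O)cc3o2)cc1
F4 | step 8 | 5,7-bis(benzyloxy)-2-(4-methoxyphenyl)chromen-4-one | COc1ccc(-c2cc(=O)c3c(OCc4ccccc4)cc(OCc4ccccc4)cc3o2)cc1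
F5 | step 8 | 5,7-bis(benzyloxy)-8-iodo-2-(4-methoxyphenyl)chromen-4-one | COc1ccc(-c2cc(=O)c3c(OCc4ccccc4)cc(OCc4ccccc4)c(I)c3o2)cc1
F6 | step 8 | 5,7-bis(benzyloxy)-2-(4-methoxyphenyl)-8-(4,4,5,5-tetramethyl-1,3,2-dioxaborolan-2-yl)chromen-4-one | COc1ccc(-c2cc(=O)c3c(OCc4ccccc4)cc(OCc4ccccc4)c(B4OC(C)(C)C(C)(C)O4)c3o2)cc1
F7 | step 8 | 5,7-bis(benzyloxy)-8-{5,7-bis(benzyloxy)-2-[4-(benzyloxy)phenyl]-4-oxochromen-6-yl}-2-(4-methoxyphenyl)chromen-4-one | COc1ccc(-c2cc(=O)c3c(OCc4ccccc4)cc(OCc4ccccc4)c(-c4c(OCc5ccccc5)cc5oc(-c6ccc(OCc7ccccc7)cc6)cc(=O)c5c4OCc4ccccc4)c3o2)cc1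
F8 | step 6 | 1-(4-methoxyphenyl)-1,3-bis(trimethylsilyloxy)buta-1,3-diene (inner alkene geometry not defined) | COc1ccc(cc1)C(O[Si](C)(C)C)=CC(O[Si](C)(C)C)=C
F9 | step 7 | 2-{5,7-bis(benzyloxy)-2-[4-(benzyloxy)phenyl]-4-oxochromen-6-yl}acetic acid | OC(=O)Cc1c(OCc2ccccc2)cc2oc(-c3ccc(OCc4ccccc4)cc3)cc(=O)c2c1OCc1ccccc1
F10 | step 7 | 2-{5,7-bis(benzyloxy)-2-[4-(benzyloxy)phenyl]-4-oxochromen-6-yl}-N-methoxy-N-methylacetamide | CON(C)C(=O)Cc1c(OCc2ccccc2)cc2oc(-c3ccc(OCc4ccccc4)cc3)cc(=O)c2c1OCc1ccccc1
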